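**Retrosynthetic overview**

1. The target is traced back to a diphenylmethylene ketal across O4/O5 carrying benzoates on O1/O2, then to a hydroquinone with tert-butyl on O5 and triisopropylsilyl on O2, and then to the corresponding 1,4-benzoquinone.
2. The strategy rests on the hexasubstituted central ring, numbered C1(OBz), C2(OBz), C3(aryl), C4(OH), C5(OH), C6(aryl). At the quinone level C1 and C4 are carbonyls; the unit C4–C5(O)=C6(aryl)–C1 is a ring-opened 3-alkoxy-4-arylcyclobutenedione and C2(O)–C3(aryl) is an aryl ynol ether.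
3. The key disconnection is C1–C2 and C3–C4: cobalt opens the four-membered dione and the ynol ether is taken up. The central ring is the only ring formed, by expansion of the cyclobutenedione.
4. The two enol oxygens arrive differently protected, so acid frees O5, the O4/O5 catechol is bridged, fluoride frees O2, O1/O2 are benzoylated, and one hydrogenolysis removes the bridge and the benzyl ethers.
5. The dione comes from squaric acid (di-tert-butyl ester, aryllithium 1,2-addition, rearrangement); the ynol ether comes from 4-benzyloxyphenylacetylene by acetylide oxidation and O-silylation.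

Key step: step 4

Remark: the target has no stereogenic element, so no stereocontrol is needed. Because the two outer aryl groups are identical, the O1/O2 and O4/O5 pairs are interchangeable, and a 1,2-silyl shift between O1 and O2 leads to the same compounds 16 and 17.

**Route**

Step 1
Reactants: 1 squaric acid
Product: 2 di-tert-butyl squarate (3,4-di-tert-butoxycyclobut-3-ene-1,2-dione)
Conditions: t-BuOC(=NH)CCl3 (3 equiv), THF/CH2Cl2, rt
Reagents that add atoms: tert-butyl 2,2,2-trichloroacetimidate, CC(C)(C)OC(=N)C(Cl)(Cl)Cl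
Why: Imidate tert-butylation of an acid, in which the vinylogous diacid protonates the imidate and the ion pair collapses to the O-tert-butyl vinylogous ester, so that every proton ends up on trichloroacetamide and the acid-labile diester is never exposed to acid.

Step 2
Reactants: 3 1-benzyloxy-4-bromobenzene; 2 di-tert-butyl squarate
Product: 7 3-tert-butoxy-4-(4-benzyloxyphenyl)cyclobut-3-ene-1,2-dione, via 4-benzyloxyphenyllithium 4 (not isolated), via lithium cyclobutenolate adduct 5 (not isolated), via tertiary trifluoroacetate 6 (not isolated)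
Conditions: n-BuLi, THF, −78 °C; add to 2, THF, −78 °C; TFAA, −78 → 0 °C; aq NaHCO3
Reagents that add atoms: none
Why: Bromine–lithium exchange, 1,2-addition of the aryllithium to one squarate carbonyl and trifluoroacetylation-triggered ionisation with loss of one tert-butyl group from the alkoxy-stabilised cyclobutenyl cation (the standard squarate to 3-alkoxy-4-arylcyclobutenedione rearrangement) should give 7, the symmetry of 2 leaving no regiochemical question.

Step 3
Reactants: 8 1-benzyloxy-4-ethynylbenzene
Product: 11 [(4-benzyloxyphenyl)ethynyloxy]triisopropylsilane, via lithium arylacetylide 9 (not isolated), via lithium arylethynolate 10 (not isolated)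
Conditions: LiHMDS, THF, −78 °C; t-BuOOLi (from t-BuOOH + LiHMDS), −78 → 0 °C; TIPSOTf, −78 → 0 °C
Reagents that add atoms: tert-butyl hydroperoxide, CC(C)(C)OO; triisopropylsilyl trifluoromethanesulfonate, CC(C)[Si](OS(=O)(=O)C(F)(F)F)(C(C)C)C(C)C
Why: Oxidation of a lithium acetylide by lithium tert-butyl peroxide (electrophilic oxygen transfer to the ynolate) followed by O-silylation with the bulky silyl triflate is the established one-flask route to triisopropylsilyl ynol ethers, and LiHMDS is too weak a base to attack the benzyl ether.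

Step 4
Reactants: 7 3-tert-butoxy-4-(4-benzyloxyphenyl)cyclobut-3-ene-1,2-dione; 11 [(4-benzyloxyphenyl)ethynyloxy]triisopropylsilane
Product: 14 2-tert-butoxy-3,6-bis(4-benzyloxyphenyl)-5-(triisopropylsilyloxy)-1,4-benzoquinone, via chlorobis(triphenylphosphine)maleoylcobalt complex 12 (not isolated), via cationic bis(acetonitrile)maleoylcobalt tetrafluoroborate 13 (not isolated)
Conditions: ClCo(PPh3)3, PhH, rt; evaporate; AgBF4, MeCN, 0 °C → rt, filter AgCl; 11, MeCN, rt → 50 °C
Reagents that add atoms: none
Why: Proposed new method: a silyl ynol ether has not been used as the two-carbon partner of a maleoylcobalt complex; the closest known reaction type is the quinone synthesis from cyclobutenedione-derived maleoyl- and phthaloylcobalt complexes and alkyl, aryl or alkoxy alkynes after halide abstraction or Lewis-acid activation. Cobalt(I) adds oxidatively across the strained C(O)–C(O) bond of 7 to give the five-membered diacyl metallacycle 12; silver ion removes chloride so that the ynol ether can bind next to the acyl groups of 13, one acyl migrates to the alkyne, and C–C reductive elimination from the seven-membered metallacycle releases the quinone. The six-membered ring is thus closed as a formal [4+2] union of the four carbons of the opened dione with the two alkyne carbons, the second bond by reductive elimination, and no stereocentre is formed. The step needs head-to-tail regiochemistry, C2(OSi) on C1 and C3(aryl) on C4, so that the aryl groups end up para. This should follow from matched polarisation: the aryl-bearing carbon is the nucleophilic end of the ynol ether and C4 is the more electrophilic acyl (C1 is a vinylogous ester carbonyl through C6=C5–OtBu), and the reverse orientation would also place OTIPS and OtBu on either side of one carbonyl. Chloride abstraction is chosen over an oxophilic Lewis acid such as SnCl4, which would bind the basic C1 carbonyl, could invert this bias and would endanger the tert-butyl and silyl groups.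

Step 5
Reactants: 14 2-tert-butoxy-3,6-bis(4-benzyloxyphenyl)-5-(triisopropylsilyloxy)-1,4-benzoquinone
Product: 15 2-tert-butoxy-3,6-bis(4-benzyloxyphenyl)-5-(triisopropylsilyloxy)benzene-1,4-diol
Conditions: Na2S2O4, EtOAc/H2O, rt, Ar
Reagents that add atoms: none
Why: Dithionite reduction of a 1,4-benzoquinone to the hydroquinone is fast in a two-phase system near neutral pH, which should spare the silyl vinylogous ester until it has become a robust aryl silyl ether, and it leaves benzyl and tert-butyl ethers untouched.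

Step 6
Reactants: 15 2-tert-butoxy-3,6-bis(4-benzyloxyphenyl)-5-(triisopropylsilyloxy)benzene-1,4-diol
Product: 16 3,6-bis(4-benzyloxyphenyl)-5-(triisopropylsilyloxy)benzene-1,2,4-triol
Conditions: TFA, Et3SiH, CH2Cl2, 0 °C, Ar
Reagents that add atoms: none
Why: Acidolysis of the aryl tert-butyl ether through the tert-butyl cation, which triethylsilane reduces to isobutane before it can alkylate the electron-rich rings, should leave the aryl silyl and benzyl ethers intact and expose the C4/C5 catechol.

Step 7
Reactants: 16 3,6-bis(4-benzyloxyphenyl)-5-(triisopropylsilyloxy)benzene-1,2,4-triol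
Product: 17 4,7-bis(4-benzyloxyphenyl)-2,2-diphenyl-6-(triisopropylsilyloxy)-1,3-benzodioxol-5-ol
Conditions: Ph2CCl2, pyridine, MeCN, 40 °C, Ar
Reagents that add atoms: dichlorodiphenylmethane, ClC(Cl)(c1ccccc1)c1ccccc1
Why: Catechol protection as a 2,2-diphenyl-1,3-benzodioxole (two successive SN1 substitutions at the dichloride) can close only across O4/O5, the sole pair of adjacent free hydroxyls, so the C1 hydroxyl stays free and any chlorodiphenylmethyl ether formed there reverts on aqueous work-up.

Step 8
Reactants: 17 4,7-bis(4-benzyloxyphenyl)-2,2-diphenyl-6-(triisopropylsilyloxy)-1,3-benzodioxol-5-ol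
Product: 19 4,7-bis(4-benzyloxyphenyl)-2,2-diphenyl-1,3-benzodioxole-5,6-diyl dibenzoate, via 4,7-bis(4-benzyloxyphenyl)-2,2-diphenyl-1,3-benzodioxole-5,6-diol 18 (not isolated)
Conditions: TBAF, THF, 0 °C, Ar; then BzCl, Et3N, DMAP, 0 °C → rt
Reagents that add atoms: benzoyl chloride, O=C(Cl)c1ccccc1
Why: Fluoride cleavage of the aryl silyl ether followed in the same flask by DMAP-catalysed O-benzoylation of both phenolic oxygens avoids isolating the oxidation-prone catechol and does not affect the ketal or the benzyl ethers.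

Step 9
Reactants: 19 4,7-bis(4-benzyloxyphenyl)-2,2-diphenyl-1,3-benzodioxole-5,6-diyl dibenzoate
Product: 20 4,5-dihydroxy-3,6-bis(4-hydroxyphenyl)-1,2-phenylene dibenzoate (target)
Conditions: H2 (1 atm), Pd/C, EtOAc/THF, rt
Reagents that add atoms: none
Why: Palladium-catalysed hydrogenolysis cleaves the two benzyl ethers and the doubly benzylic C–O bonds of the diphenylmethylene ketal under neutral conditions in which aryl benzoates are stable and, having no neighbouring free hydroxyl, have no path for acyl migration.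

**Compound list**

1 | squaric acid (3,4-dihydroxycyclobut-3-ene-1,2-dione) | O=C1C(O)=C(O)C1=O | starting material
2 | di-tert-butyl squarate (3,4-di-tert-butoxycyclobut-3-ene-1,2-dione) | O=C1C(OC(C)(C)C)=C(OC(C)(C)C)C1=O | intermediate
3 | 1-benzyloxy-4-bromobenzene | Brc1ccc(OCc2ccccc2)cc1 | starting material
4 | 4-benzyloxyphenyllithium | [Li]c1ccc(OCc2ccccc2)cc1 | intermediate
5 | lithium 1-(4-benzyloxyphenyl)-2,3-di-tert-butoxy-4-oxocyclobut-2-en-1-olate | [Li]OC1(c2ccc(OCc3ccccc3)cc2)C(OC(C)(C)C)=C(OC(C)(C)C)C1=O | intermediate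
6 | 1-(4-benzyloxyphenyl)-2,3-di-tert-butoxy-4-oxocyclobut-2-en-1-yl trifluoroacetate | O=C(OC1(c2ccc(OCc3ccccc3)cc2)C(OC(C)(C)C)=C(OC(C)(C)C)C1=O)C(F)(F)F | intermediate
7 | 3-tert-butoxy-4-(4-benzyloxyphenyl)cyclobut-3-ene-1,2-dione | O=C1C(=O)C(OC(C)(C)C)=C1c1ccc(OCc2ccccc2)cc1 | intermediate
8 | 1-benzyloxy-4-ethynylbenzene | C#Cc1ccc(OCc2ccccc2)cc1 | starting material
9 | lithium (4-benzyloxyphenyl)acetylide | [Li]C#Cc1ccc(OCc2ccccc2)cc1 | intermediate
10 | lithium 2-(4-benzyloxyphenyl)ethynolate | [Li]OC#Cc1ccc(OCc2ccccc2)cc1 | intermediate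
11 | [(4-benzyloxyphenyl)ethynyloxy]triisopropylsilane | CC(C)[Si](OC#Cc1ccc(OCc2ccccc2)cc1)(C(C)C)C(C)C | intermediate
12 | chlorobis(triphenylphosphine)cobalt metallacycle of 7 (cobalt between the two acyl carbons; 1-cobaltacyclopent-3-ene-2,5-dione bearing 3-aryl and 4-tert-butoxy) | O=C1C(c2ccc(OCc3ccccc3)cc2)=C(OC(C)(C)C)C(=O)[Co-2]1(Cl)([P+](c1ccccc1)(c1ccccc1)c1ccccc1)[P+](c1ccccc1)(c1ccccc1)c1ccccc1 | intermediate
13 | bis(acetonitrile)bis(triphenylphosphine)cobalt metallacycle of 7, tetrafluoroborate salt | O=C1C(c2ccc(OCc3ccccc3)cc2)=C(OC(C)(C)C)C(=O)[Co-3]1([N+]#CC)([N+]#CC)([P+](c1ccccc1)(c1ccccc1)c1ccccc1)[P+](c1ccccc1)(c1ccccc1)c1ccccc1.F[B-](F)(F)F | intermediate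
14 | 2-tert-butoxy-3,6-bis(4-benzyloxyphenyl)-5-(triisopropylsilyloxy)-1,4-benzoquinone | O=C1C(O[Si](C(C)C)(C(C)C)C(C)C)=C(c2ccc(OCc3ccccc3)cc2)C(=O)C(OC(C)(C)C)=C1c1ccc(OCc2ccccc2)cc1 | intermediate
15 | 2-tert-butoxy-3,6-bis(4-benzyloxyphenyl)-5-(triisopropylsilyloxy)benzene-1,4-diol | Oc1c(O[Si](C(C)C)(C(C)C)C(C)C)c(-c2ccc(OCc3ccccc3)cc2)c(O)c(OC(C)(C)C)c1-c1ccc(OCc2ccccc2)cc1 | intermediate
16 | 3,6-bis(4-benzyloxyphenyl)-5-(triisopropylsilyloxy)benzene-1,2,4-triol | Oc1c(O[Si](C(C)C)(C(C)C)C(C)C)c(-c2ccc(OCc3ccccc3)cc2)c(O)c(O)c1-c1ccc(OCc2ccccc2)cc1 | intermediate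
17 | 4,7-bis(4-benzyloxyphenyl)-2,2-diphenyl-6-(triisopropylsilyloxy)-1,3-benzodioxol-5-ol | Oc1c(O[Si](C(C)C)(C(C)C)C(C)C)c(-c2ccc(OCc3ccccc3)cc2)c2OC(c3ccccc3)(c3ccccc3)Oc2c1-c1ccc(OCc2ccccc2)cc1 | intermediate
18 | 4,7-bis(4-benzyloxyphenyl)-2,2-diphenyl-1,3-benzodioxole-5,6-diol | Oc1c(O)c(-c2ccc(OCc3ccccc3)cc2)c2OC(c3ccccc3)(c3ccccc3)Oc2c1-c1ccc(OCc2ccccc2)cc1 | intermediate
19 | 4,7-bis(4-benzyloxyphenyl)-2,2-diphenyl-1,3-benzodioxole-5,6-diyl dibenzoate | O=C(Oc1c(OC(=O)c2ccccc2)c(-c2ccc(OCc3ccccc3)cc2)c2OC(c3ccccc3)(c3ccccc3)Oc2c1-c1ccc(OCc2ccccc2)cc1)c1ccccc1 | intermediate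
20 | 4,5-dihydroxy-3,6-bis(4-hydroxyphenyl)-1,2-phenylene dibenzoate | O=C(Oc1c(OC(=O)c2ccccc2)c(-c2ccc(O)cc2)c(O)c(O)c1-c1ccc(O)cc1)c1ccccc1 | target

**Step count**

Total steps: 9. Longest linear sequence: 8 (steps 1, 2, 4, 5, 6, 7, 8, 9).

**Steps most likely to fail**

Step 4 (Proposed new method). The ynol ether may insert in the reverse orientation and give the meta-diaryl quinone. It may also be desilylated to a ketene at the cationic cobalt centre, or be consumed by cobalt-mediated oligomerisation before it inserts. The fallback uses known chemistry, sets out from 3 and returns at 18.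
- Bromine–lithium exchange on 3 and borylation (B(OiPr)3, then aqueous acid) give (4-benzyloxyphenyl)boronic acid F1.
- Bromanil is methanolysed (NaOMe, MeOH) to 2,5-dibromo-3,6-dimethoxy-1,4-benzoquinone F2.
- Double Suzuki–Miyaura coupling of F1 with F2 (Pd(PPh3)4, aq Na2CO3, dioxane) gives 2,5-bis(4-benzyloxyphenyl)-3,6-dimethoxy-1,4-benzoquinone F3, in which the halide positions fix the para-diaryl pattern.
- Hydrolysis of both vinylogous esters (aq NaOH, dioxane, then acid) gives 2,5-bis(4-benzyloxyphenyl)-3,6-dihydroxy-1,4-benzoquinone F4.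
- Dithionite reduction gives 3,6-bis(4-benzyloxyphenyl)benzene-1,2,4,5-tetraol F5.
- F5 is bridged with one equivalent of Ph2CCl2 (pyridine, MeCN). Its two catechol pairs are equivalent, so the mono-ketal is a single compound, expected statistically beside recoverable tetraol and bis-ketal; it is diol 18.
- 18 is benzoylated as in the second half of step 8 to reach 19.

Step 7. The electron-rich triol may be oxidised by air to a hydroxyquinone once base is present. The second C–O bond of the ketal may fail to close, and chloride or pyridinium may remove or shift the neighbouring silyl group. The fallback sets out from 16 and returns at 20; it changes the bridge to an isopropylidene ketal, put on under acid catalysis without base and taken off by aqueous acid instead of hydrogen.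
- 16 with 2,2-dimethoxypropane and catalytic TsOH (benzene, reflux, removal of methanol) gives 4,7-bis(4-benzyloxyphenyl)-2,2-dimethyl-6-(triisopropylsilyloxy)-1,3-benzodioxol-5-ol F6.
- TBAF gives 4,7-bis(4-benzyloxyphenyl)-2,2-dimethyl-1,3-benzodioxole-5,6-diol F7, which is benzoylated in the same flask as in step 8 to 4,7-bis(4-benzyloxyphenyl)-2,2-dimethyl-1,3-benzodioxole-5,6-diyl dibenzoate F8.
- Aqueous TFA cleaves the acetonide to 3,6-bis(4-benzyloxyphenyl)-4,5-dihydroxy-1,2-phenylene dibenzoate F9; aryl benzoates and benzyl ethers should survive.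
- Hydrogenolysis of the two benzyl ethers (H2, Pd/C) gives 20.

Step 1. Squaric acid is almost insoluble, so tert-butyl transfer may compete poorly with acid-induced breakdown of the imidate to isobutene, and the reaction may stop at the mono-ester. The fallback sets out from 1 and returns at 2. Squaric acid is precipitated with aqueous AgNO3 as disilver squarate F10, which is dried and alkylated in the dark with tert-butyl chloride in diethyl ether (silver-assisted SN1 alkylation) to give 2 under acid-free conditions.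

**Further compounds**

F1 | step 4 | (4-benzyloxyphenyl)boronic acid | OB(O)c1ccc(OCc2ccccc2)cc1
F2 | step 4 | 2,5-dibromo-3,6-dimethoxy-1,4-benzoquinone | COC1=C(Br)C(=O)C(OC)=C(Br)C1=O
F3 | step 4 | 2,5-bis(4-benzyloxyphenyl)-3,6-dimethoxy-1,4-benzoquinone | COC1=C(c2ccc(OCc3ccccc3)cc2)C(=O)C(OC)=C(c2ccc(OCc3ccccc3)cc2)C1=O
F4 | step 4 | 2,5-bis(4-benzyloxyphenyl)-3,6-dihydroxy-1,4-benzoquinone | OC1=C(c2ccc(OCc3ccccc3)cc2)C(=O)C(O)=C(c2ccc(OCc3ccccc3)cc2)C1=O
F5 | step 4 | 3,6-bis(4-benzyloxyphenyl)benzene-1,2,4,5-tetraol | Oc1c(O)c(-c2ccc(OCc3ccccc3)cc2)c(O)c(O)c1-c1ccc(OCc2ccccc2)cc1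
F6 | step 7 | 4,7-bis(4-benzyloxyphenyl)-2,2-dimethyl-6-(triisopropylsilyloxy)-1,3-benzodioxol-5-ol | Oc1c(O[Si](C(C)C)(C(C)C)C(C)C)c(-c2ccc(OCc3ccccc3)cc2)c2OC(C)(C)Oc2c1-c1ccc(OCc2ccccc2)cc1
F7 | step 7 | 4,7-bis(4-benzyloxyphenyl)-2,2-dimethyl-1,3-benzodioxole-5,6-diol | Oc1c(O)c(-c2ccc(OCc3ccccc3)cc2)c2OC(C)(C)Oc2c1-c1ccc(OCc2ccccc2)cc1
F8 | step 7 | 4,7-bis(4-benzyloxyphenyl)-2,2-dimethyl-1,3-benzodioxole-5,6-diyl dibenzoate | O=C(Oc1c(OC(=O)c2ccccc2)c(-c2ccc(OCc3ccccc3)cc2)c2OC(C)(C)Oc2c1-c1ccc(OCc2ccccc2)cc1)c1ccccc1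
F9 | step 7 | 3,6-bis(4-benzyloxyphenyl)-4,5-dihydroxy-1,2-phenylene dibenzoate | O=C(Oc1c(OC(=O)c2ccccc2)c(-c2ccc(OCc3ccccc3)cc2)c(O)c(O)c1-c1ccc(OCc2ccccc2)cc1)c1ccccc1
F10 | step 1 | disilver squarate | [Ag+].[Ag+].[O-]C1=C([O-])C(=O)C1=O
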